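**Plan**

- Retrosynthesis: the 3'-O–acyl bond is cut first, then the C2–C1' bond between ring C and ring B, which leaves 5,6,7-trimethoxychromone and 2,3,6-trimethoxyphenyl pivalate.
- The chromone is cut at O1–C2 and C2–C3 to an ortho-hydroxyacetophenone plus a one-carbon amide acetal; the arene is cut at C3'–O to 1,2,4-trimethoxybenzene.
- Forward: ring A is bought as 3,4,5-trimethoxyphenol and ring C is closed on it. Ring B is oxygenated and acylated separately, then joined through C2–C1' by a palladium-catalysed twofold C–H coupling. Methanolysis frees the 3'-hydroxyl.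
- Enabling feature: C2–H of ring C is the β-carbon of an enone unsubstituted at C2 and C3. In ring B, C1'–H is ortho to the 2'-methoxy and para to the 4'-methoxy group, while the only other C–H (C6') is para to the acylated 3'-oxygen.
- Stereochemistry: the target has no stereocentre and no stereogenic double bond, so nothing has to be controlled.

Key step: step 5

Remark: flavone numbering (ring A and ring C unprimed, ring B primed) is used for both coupling partners; arene 9 is taken in excess in step 5 and the surplus recovered.

**Route**

Step 1
Reactants: 1 3,4,5-trimethoxyphenol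
Product: 2 1-(6-hydroxy-2,3,4-trimethoxyphenyl)ethan-1-one
Conditions: AcOH, BF3·OEt2 (Lewis acid promoter), 90 °C; aqueous work-up
Reagents that add atoms: acetic acid, CC(=O)O
Why: BF3-mediated Friedel–Crafts acylation (Fries-type, through the aryl acetate) can only enter the two equivalent positions ortho to the hydroxyl of this symmetric phenol, and the boron chelate of the product resists a second acylation.

Step 2
Reactants: 2 1-(6-hydroxy-2,3,4-trimethoxyphenyl)ethan-1-one
Product: 4 5,6,7-trimethoxy-4H-chromen-4-one, via (E)-3-(dimethylamino)-1-(6-hydroxy-2,3,4-trimethoxyphenyl)prop-2-en-1-one 3 (not isolated)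
Conditions: DMF-DMA, toluene, 100 °C; evaporate; conc. HCl, CH2Cl2, 40 °C
Reagents that add atoms: N,N-dimethylformamide dimethyl acetal, COC(OC)N(C)C
Why: Enaminone formation by condensation of the methyl ketone with the amide acetal is followed by acid-promoted intramolecular oxa-Michael addition of the phenol and loss of dimethylamine (addition–elimination cyclisation), which should give the chromone with C2 and C3 unsubstituted.

Step 3
Reactants: 5 1,2,4-trimethoxybenzene
Product: 8 2,3,6-trimethoxyphenol, via 2,3,6-trimethoxyphenyllithium 6 (not isolated), via lithium trimethoxy(2,3,6-trimethoxyphenyl)borate 7 (not isolated)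
Conditions: n-BuLi, THF, 0 °C to rt; B(OMe)3, −78 °C to rt; AcOH, 30% aq. H2O2, 0 °C to rt
Reagents that add atoms: hydrogen peroxide, OO (oxygen of the phenol); trimethyl borate, COB(OC)OC (boron and methoxy groups of 7 only); n-butyllithium, [Li]CCCC (lithium of 6 and 7 only)
Why: Directed ortho-metalation occurs at C3, the only position flanked by two methoxy groups, and the borate then undergoes the usual peroxide-induced 1,2-shift of the aryl group from boron to oxygen (lithiation–borylation–oxidation).

Step 4
Reactants: 8 2,3,6-trimethoxyphenol
Product: 9 2,3,6-trimethoxyphenyl pivalate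
Conditions: NaH, THF, 0 °C; PivCl, 0 °C to rt
Reagents that add atoms: pivaloyl chloride, CC(C)(C)C(Cl)=O
Why: O-Acylation of the sodium phenoxide with an acid chloride (nucleophilic acyl substitution) is reliable even for a phenol flanked by two methoxy groups, and it makes the future 3'-oxygen the only electron-poor oxygen of the ring.

Step 5
Reactants: 4 5,6,7-trimethoxy-4H-chromen-4-one; 9 2,3,6-trimethoxyphenyl pivalate
Product: 10 2,5,6-trimethoxy-3-(5,6,7-trimethoxy-4-oxo-4H-chromen-2-yl)phenyl pivalate
Conditions: Pd(OAc)2 (10 mol %), AgOAc (3 equiv), PivOH, 110 °C; 9 (4 equiv)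
Reagents that add atoms: none
Why: Pd(OPiv)2, formed from Pd(OAc)2 in pivalic acid, should palladate the arene by concerted metalation–deprotonation; the arylpalladium species then adds across C2=C3 of the chromone with the aryl group on the β-carbon C2 and palladium on C3, and after equilibration through the oxygen-bound palladium enolate a syn β-hydride elimination removes the C2 hydrogen and restores the pyranone, AgOAc returning zerovalent palladium to divalent palladium. The closest known reaction type is the palladium-catalysed oxidative twofold C–H coupling of chromones with arenes under Pd(OAc)2/AgOAc/PivOH, an intermolecular Fujiwara–Moritani-type arylation. Only the C2–C1' bond forms; no ring closes and no stereocentre arises. On the arene, C1'–H is ortho to the in-plane 2'-methoxy group and para to the 4'-methoxy group, whereas C6'–H has para to it the 3'-oxygen whose lone pair is drawn into the pivaloyl carbonyl, so metalation should favour C1'. On the chromone, carbopalladation in the conjugate sense excludes arylation at C3, and the excess of 9 is meant to outrun palladation at C8–H of ring A. The ester is a pivalate so that acyl exchange with the medium is degenerate.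

Step 6
Reactants: 10 2,5,6-trimethoxy-3-(5,6,7-trimethoxy-4-oxo-4H-chromen-2-yl)phenyl pivalate
Product: 11 agecorynin G [2-(3-hydroxy-2,4,5-trimethoxyphenyl)-5,6,7-trimethoxy-4H-chromen-4-one]
Conditions: NaOMe, MeOH/THF, rt; then aq. HCl
Reagents that add atoms: none
Why: Methoxide transesterification of an aryl ester (Zemplén-type methanolysis) is driven by the phenoxide leaving group and should leave the six methyl ethers and the 2-aryl-pyranone untouched at room temperature.

**Compound list**

1 | 3,4,5-trimethoxyphenol | COc1cc(O)cc(OC)c1OC | starting material
2 | 1-(6-hydroxy-2,3,4-trimethoxyphenyl)ethan-1-one | CC(=O)c1c(O)cc(OC)c(OC)c1OC | intermediate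
3 | (E)-3-(dimethylamino)-1-(6-hydroxy-2,3,4-trimethoxyphenyl)prop-2-en-1-one | CN(C)/C=C/C(=O)c1c(O)cc(OC)c(OC)c1OC | intermediate (not isolated)
4 | 5,6,7-trimethoxy-4H-chromen-4-one | COc1cc2occc(=O)c2c(OC)c1OC | intermediate
5 | 1,2,4-trimethoxybenzene | COc1ccc(OC)c(OC)c1 | starting material
6 | 2,3,6-trimethoxyphenyllithium | [Li]c1c(OC)ccc(OC)c1OC | intermediate (not isolated)
7 | lithium trimethoxy(2,3,6-trimethoxyphenyl)borate | [Li+].COc1ccc(OC)c([B-](OC)(OC)OC)c1OC | intermediate (not isolated)
8 | 2,3,6-trimethoxyphenol | COc1ccc(OC)c(O)c1OC | intermediate
9 | 2,3,6-trimethoxyphenyl pivalate | COc1ccc(OC)c(OC(=O)C(C)(C)C)c1OC | intermediate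
10 | 2,5,6-trimethoxy-3-(5,6,7-trimethoxy-4-oxo-4H-chromen-2-yl)phenyl pivalate | COc1cc(-c2cc(=O)c3c(OC)c(OC)c(OC)cc3o2)c(OC)c(OC(=O)C(C)(C)C)c1OC | intermediate
11 | agecorynin G | COc1cc(-c2cc(=O)c3c(OC)c(OC)c(OC)cc3o2)c(OC)c(O)c1OC | target

**Count**

Total steps: 6. Longest linear sequence: 4 steps (steps 1, 2, 5, 6; the arene branch, steps 3, 4, 5, 6, is equally long).

**Steps most likely to fail**

Step 5 (key coupling). Palladation may spread over C1' and C6' of the arene, the electron-rich arene may homocouple, and C8–H of ring A may be metalated in competition; each of these would drain the cross-coupling. The fallback sets out from 9 and 2 and builds ring C instead of arylating it. Rieche formylation of 9 (Cl2CHOMe, TiCl4, CH2Cl2, 0 °C) is a Friedel–Crafts substitution that should respond more steeply to the para-methoxy group than palladation does, and its orientation can be checked and purified on a small building block. It should give 3-formyl-2,5,6-trimethoxyphenyl pivalate F1. Claisen–Schmidt condensation of F1 with acetophenone 2 (KOH, EtOH, rt), during which the pivalate is saponified, should give (E)-3-(3-hydroxy-2,4,5-trimethoxyphenyl)-1-(6-hydroxy-2,3,4-trimethoxyphenyl)prop-2-en-1-one F2. Oxidative cyclisation with catalytic I2 in DMSO at 130 °C then closes ring C and rejoins the route at target 11.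

Step 6 (methanolysis). Acyl substitution at a pivalate flanked by two methoxy groups may be slow enough for methoxide to add at C2 of the pyranone and open ring C. The fallback sets out from 8 and carries the 3'-oxygen as a carbonate that is removed by hydrogenolysis. Benzyl chloroformate and pyridine in CH2Cl2 should give benzyl 2,3,6-trimethoxyphenyl carbonate F3, which keeps the 3'-oxygen electron-poor. Coupling of F3 with 4 under the conditions of step 5 should give benzyl 2,5,6-trimethoxy-3-(5,6,7-trimethoxy-4-oxo-4H-chromen-2-yl)phenyl carbonate F4. Hydrogenolysis (H2, Pd/C, EtOAc, rt) removes the benzyl group, the carbonic half-ester loses carbon dioxide, and the route is rejoined at target 11 without any base.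

Step 3 (lithiation–borylation–oxidation). The hindered aryllithium may be trapped incompletely by B(OMe)3, and the very electron-rich phenol may be oxidised further by excess peroxide towards quinones. The fallback sets out from 5, lithiates as in step 3 (aryllithium 6) and quenches with DMF to give 2,3,6-trimethoxybenzaldehyde F5. Baeyer–Villiger (Dakin-type) oxidation with one equivalent of mCPBA in CH2Cl2, in which the electron-rich aryl group migrates, should give 2,3,6-trimethoxyphenyl formate F6; this keeps the phenol masked until the oxidant is consumed. Methanolysis with catalytic K2CO3 in MeOH releases the phenol and rejoins the route at 8.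

**Further compounds**

F1 | step 5 | 3-formyl-2,5,6-trimethoxyphenyl pivalate | COc1cc(C=O)c(OC)c(OC(=O)C(C)(C)C)c1OC
F2 | step 5 | (E)-3-(3-hydroxy-2,4,5-trimethoxyphenyl)-1-(6-hydroxy-2,3,4-trimethoxyphenyl)prop-2-en-1-one | COc1cc(/C=C/C(=O)c2c(O)cc(OC)c(OC)c2OC)c(OC)c(O)c1OC
F3 | step 6 | benzyl 2,3,6-trimethoxyphenyl carbonate | COc1ccc(OC)c(OC(=O)OCc2ccccc2)c1OC
F4 | step 6 | benzyl 2,5,6-trimethoxy-3-(5,6,7-trimethoxy-4-oxo-4H-chromen-2-yl)phenyl carbonate | COc1cc(-c2cc(=O)c3c(OC)c(OC)c(OC)cc3o2)c(OC)c(OC(=O)OCc2ccccc2)c1OC
F5 | step 3 | 2,3,6-trimethoxybenzaldehyde | COc1ccc(OC)c(C=O)c1OC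
F6 | step 3 | 2,3,6-trimethoxyphenyl formate | COc1ccc(OC)c(OC=O)c1OC
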